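The synthesis rests on cutting the O1–C8a bond of ring C. The feature used is the para relation of the C5 and C8 hydroxyls. Ring A is a reduced 1,4-benzoquinone, and in its oxidised form C8a, the only unsubstituted ring carbon, lies β to both the C5 and the C4 carbonyl. One electrolysis turns an open-chain acylhydroquinone into the acylquinone. It then frees the C2 aldehyde enol, whose oxygen adds to C8a and closes the pyranone, and the anode carries the adduct on to an isolable 5,8-quinone. The precursor is a racemic 1,2-diaryl-3,3-dimethoxypropan-1-one, made by oxidative aryl migration in a chalcone. Hydrogenation then delivers the target.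

Key step: step 9

Remark on stereochemistry: the target has no stereocentre and no hindered axis, so it is achiral and there is no enantiomer to select. The one sp3 stereocentre that appears on the way (the α-carbon of the propanones) is carried as a racemate and becomes sp2 in the key step.

Atom map: aryl C1, C2, C3, C4, C5, C6 of ring A in the acetophenones and propanones become C4a, C5, C6, C7, C8, C8a of the chromone.

Design points:
- O5 must never be a free phenol beside an unmasked C2, because the ordinary chromone closure through O5 would then win. The hydroquinone therefore stays diacetylated until just before the electrolysis.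
- The electrolysis starts in a buffer that leaves the acetal intact. Acid is added only after the first two electrons per molecule have passed.
- The β-keto acetal comes directly from a chalcone. This uses the ring-B aldehyde without homologation and places the persulfate hydroxylation on a simple acetophenone.
- Thallium salts are highly toxic and need dedicated handling and waste treatment.

Step 1
Reactants: 1 2',3',4'-trihydroxyacetophenone (gallacetophenone)
Product: 2 1-(4-benzyloxy-2,3-dihydroxyphenyl)ethanone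
Conditions: BnBr (1.0 equiv), NaHCO3, NaI (cat.), DMF, 40 °C, N2
Reagents that add atoms: benzyl bromide, BrCc1ccccc1
Why: Williamson etherification in which bicarbonate ionises only the 4-OH, the most acidic phenol because it is para to the acetyl group, while the 2-OH is tied up in a hydrogen bond to the ketone and the 3-OH is flanked on both sides.

Step 2
Reactants: 2 1-(4-benzyloxy-2,3-dihydroxyphenyl)ethanone
Product: 3 1-(4-benzyloxy-2-hydroxy-3-methoxyphenyl)ethanone
Conditions: MeI (1.1 equiv), K2CO3 (1.1 equiv), acetone, rt to reflux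
Reagents that add atoms: iodomethane, CI
Why: Chelation-controlled Williamson methylation: the 2-OH remains hydrogen-bonded to the carbonyl and is inert to one equivalent of MeI with carbonate, so the 3-OH alone is alkylated.

Step 3
Reactants: 3 1-(4-benzyloxy-2-hydroxy-3-methoxyphenyl)ethanone
Product: 5 1-(4-benzyloxy-2,5-dihydroxy-3-methoxyphenyl)ethanone, via potassium aryl sulfate 4 (not isolated)
Conditions: K2S2O8, aq KOH, pyridine, 0 to 20 °C; acidify to pH 4, extract unchanged 3; then aq HCl, 85 °C
Reagents that add atoms: potassium persulfate, [K+].[K+].[O-]S(=O)(=O)OOS(=O)(=O)[O-]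
Why: Elbs persulfate oxidation: the phenoxide of 3 attacks the peroxide oxygen through C5, the free position para to O2, to give sulfate 4, which resists further oxidation and is hydrolysed by acid after unchanged 3 has been extracted for recycling.

Step 4
Reactants: 6 3-hydroxy-4,5-dimethoxybenzaldehyde
Product: 7 3-benzyloxy-4,5-dimethoxybenzaldehyde
Conditions: BnBr, K2CO3, DMF, rt
Reagents that add atoms: benzyl bromide, BrCc1ccccc1
Why: Plain Williamson benzylation of the only phenol, which gives ring B a protecting group that falls in the final hydrogenation.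

Step 5
Reactants: 5 1-(4-benzyloxy-2,5-dihydroxy-3-methoxyphenyl)ethanone; 7 3-benzyloxy-4,5-dimethoxybenzaldehyde
Product: 8 (E)-1-(4-benzyloxy-2,5-dihydroxy-3-methoxyphenyl)-3-(3-benzyloxy-4,5-dimethoxyphenyl)prop-2-en-1-one
Conditions: KOH (50 % aq), EtOH, degassed, Ar, rt; cold dil. HCl
Reagents that add atoms: none
Why: Claisen–Schmidt condensation, in which the enolate of the methyl ketone adds to the non-enolisable aldehyde and E1cB dehydration gives the conjugated E-alkene as the thermodynamic product; oxygen is excluded because the hydroquinone anion is air-sensitive.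

Step 6
Reactants: 8 (E)-1-(4-benzyloxy-2,5-dihydroxy-3-methoxyphenyl)-3-(3-benzyloxy-4,5-dimethoxyphenyl)prop-2-en-1-one
Product: 9 (E)-1-(2,5-diacetoxy-4-benzyloxy-3-methoxyphenyl)-3-(3-benzyloxy-4,5-dimethoxyphenyl)prop-2-en-1-one
Conditions: Ac2O, pyridine, DMAP (cat.), rt
Reagents that add atoms: acetic anhydride, CC(=O)OC(C)=O
Why: DMAP-catalysed O-acetylation caps both phenols, which shields the hydroquinone from thallium(III) in the next step and keeps O5 from acting as a nucleophile once the C2 acetal is in place.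

Step 7
Reactants: 9 (E)-1-(2,5-diacetoxy-4-benzyloxy-3-methoxyphenyl)-3-(3-benzyloxy-4,5-dimethoxyphenyl)prop-2-en-1-one
Product: 10 (±)-1-(2,5-diacetoxy-4-benzyloxy-3-methoxyphenyl)-2-(3-benzyloxy-4,5-dimethoxyphenyl)-3,3-dimethoxypropan-1-one
Conditions: Tl(NO3)3·3H2O (1.1 equiv), MeOH/HC(OMe)3 1:1, rt; aq NaHCO3
Reagents that add atoms: methanol, CO
Why: Thallium(III) nitrate oxidative rearrangement of a chalcone: oxythallation of the enone, 1,2-shift of the electron-rich ring B (assisted by its para methoxy group) with loss of thallium(I), and capture of the oxocarbenium ion by methanol give the β-keto acetal, whose new α-stereocentre forms as a racemate and is erased in step 9.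

Step 8
Reactants: 10 (±)-1-(2,5-diacetoxy-4-benzyloxy-3-methoxyphenyl)-2-(3-benzyloxy-4,5-dimethoxyphenyl)-3,3-dimethoxypropan-1-one
Product: 11 (±)-1-(4-benzyloxy-2,5-dihydroxy-3-methoxyphenyl)-2-(3-benzyloxy-4,5-dimethoxyphenyl)-3,3-dimethoxypropan-1-one
Conditions: K2CO3 (2.2 equiv), degassed MeOH, 0 °C, Ar; pH 6 phosphate buffer
Reagents that add atoms: none
Why: Base-mediated methanolysis (transesterification) of aryl acetates is far faster than any reaction of the base-stable acetal, and the low temperature, short contact time and near-neutral quench are chosen to avoid E1cB loss of methoxide and any acid contact while O5 is free.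

Step 9
Reactants: 11 (±)-1-(4-benzyloxy-2,5-dihydroxy-3-methoxyphenyl)-2-(3-benzyloxy-4,5-dimethoxyphenyl)-3,3-dimethoxypropan-1-one
Product: 15 7-benzyloxy-3-(3-benzyloxy-4,5-dimethoxyphenyl)-6-methoxychromene-4,5,8-trione, via acylquinone acetal 12 (not isolated), via quinone enol 13 (not isolated), via ring-closed hydroquinone 14 (not isolated)
Conditions: divided cell, carbon-felt anode, Pt cathode, about +0.7 V vs Ag/AgCl (set from a voltammogram of 11); (i) MeCN/H2O 4:1, 0.1 M LiClO4, AcOH/NaOAc (pH about 4.5), 0 °C, 2 F/mol; (ii) add TFA (10 vol %), 25 °C, further 2 F/mol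
Reagents that add atoms: water, O
Why: Proposed new method: at the set potential the hydroquinone of 11 gives up two electrons and two protons to form acylquinone 12 while the buffered medium leaves the acetal untouched, so O5 is already a carbonyl oxygen before C2 is unmasked. The added acid then hydrolyses the acetal (O1 comes from water) to the Z-enol 13, whose oxygen attacks C8a, the only unsubstituted quinone carbon and the β-position of both the C5 and the C4 carbonyl, in a 6-endo-trig oxa-Michael closure of the pyranone. Tautomerisation gives hydroquinone 14, which the anode reoxidises to 15, so no quinone is spent as a sacrificial oxidant. The closest known reactions are the oxidation of acylhydroquinones to 2-acylquinones and the addition of water, alcohols or carboxylates to C3 of 2-acylquinones; joining them to an acetal unmasking in one cell is untested. No stereocentre is created and the racemic α-centre of 11 becomes the sp2 carbon C3. Chemoselectivity rests on the wide gap expected between the hydroquinone wave and that of the trialkoxy ring B, and water that reaches C8a ahead of the enol would still put O1 on C8a and could condense with C2 to the same product.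

Step 10
Reactants: 15 7-benzyloxy-3-(3-benzyloxy-4,5-dimethoxyphenyl)-6-methoxychromene-4,5,8-trione
Product: 16 5,7,8-trihydroxy-3-(3-hydroxy-4,5-dimethoxyphenyl)-6-methoxychromen-4-one (5,7,8,3'-tetrahydroxy-6,4',5'-trimethoxyisoflavone)
Conditions: H2 (1 atm), 10 % Pd/C, THF/MeOH, rt; filtration and concentration under Ar
Reagents that add atoms: none
Why: Catalytic hydrogenation first reduces the quinone to the 5,8-hydroquinone and then hydrogenolyses both benzyl ethers, while the conjugated C2=C3 bond of an isoflavone is reduced much more slowly, so the uptake is stopped after three equivalents.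

Compound list

1 | 2',3',4'-trihydroxyacetophenone (gallacetophenone) | CC(=O)c1ccc(O)c(O)c1O | starting material
2 | 1-(4-benzyloxy-2,3-dihydroxyphenyl)ethanone | CC(=O)c1ccc(OCc2ccccc2)c(O)c1O | intermediate
3 | 1-(4-benzyloxy-2-hydroxy-3-methoxyphenyl)ethanone | CC(=O)c1ccc(OCc2ccccc2)c(OC)c1O | intermediate
4 | potassium 5-acetyl-2-benzyloxy-4-hydroxy-3-methoxyphenyl sulfate | CC(=O)c1cc(OS(=O)(=O)[O-])c(OCc2ccccc2)c(OC)c1O.[K+] | intermediate
5 | 1-(4-benzyloxy-2,5-dihydroxy-3-methoxyphenyl)ethanone | CC(=O)c1cc(O)c(OCc2ccccc2)c(OC)c1O | intermediate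
6 | 3-hydroxy-4,5-dimethoxybenzaldehyde | COc1cc(C=O)cc(O)c1OC | starting material
7 | 3-benzyloxy-4,5-dimethoxybenzaldehyde | COc1cc(C=O)cc(OCc2ccccc2)c1OC | intermediate
8 | (E)-1-(4-benzyloxy-2,5-dihydroxy-3-methoxyphenyl)-3-(3-benzyloxy-4,5-dimethoxyphenyl)prop-2-en-1-one | COc1cc(/C=C/C(=O)c2cc(O)c(OCc3ccccc3)c(OC)c2O)cc(OCc2ccccc2)c1OC | intermediate
9 | (E)-1-(2,5-diacetoxy-4-benzyloxy-3-methoxyphenyl)-3-(3-benzyloxy-4,5-dimethoxyphenyl)prop-2-en-1-one | COc1cc(/C=C/C(=O)c2cc(OC(C)=O)c(OCc3ccccc3)c(OC)c2OC(C)=O)cc(OCc2ccccc2)c1OC | intermediate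
10 | (±)-1-(2,5-diacetoxy-4-benzyloxy-3-methoxyphenyl)-2-(3-benzyloxy-4,5-dimethoxyphenyl)-3,3-dimethoxypropan-1-one (racemate) | COC(OC)C(C(=O)c1cc(OC(C)=O)c(OCc2ccccc2)c(OC)c1OC(C)=O)c1cc(OC)c(OC)c(OCc2ccccc2)c1 | intermediate
11 | (±)-1-(4-benzyloxy-2,5-dihydroxy-3-methoxyphenyl)-2-(3-benzyloxy-4,5-dimethoxyphenyl)-3,3-dimethoxypropan-1-one (racemate) | COC(OC)C(C(=O)c1cc(O)c(OCc2ccccc2)c(OC)c1O)c1cc(OC)c(OC)c(OCc2ccccc2)c1 | intermediate
12 | (±)-2-[2-(3-benzyloxy-4,5-dimethoxyphenyl)-3,3-dimethoxypropanoyl]-5-benzyloxy-6-methoxy-1,4-benzoquinone (racemate) | COC(OC)C(C(=O)C1=CC(=O)C(OCc2ccccc2)=C(OC)C1=O)c1cc(OC)c(OC)c(OCc2ccccc2)c1 | intermediate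
13 | 2-[(Z)-2-(3-benzyloxy-4,5-dimethoxyphenyl)-3-hydroxyprop-2-enoyl]-5-benzyloxy-6-methoxy-1,4-benzoquinone | O/C=C(/c1cc(OC)c(OC)c(OCc2ccccc2)c1)C(=O)C1=CC(=O)C(OCc2ccccc2)=C(OC)C1=O | intermediate
14 | 7-benzyloxy-3-(3-benzyloxy-4,5-dimethoxyphenyl)-5,8-dihydroxy-6-methoxychromen-4-one | COc1c(O)c2c(=O)c(-c3cc(OC)c(OC)c(OCc4ccccc4)c3)coc2c(O)c1OCc1ccccc1 | intermediate
15 | 7-benzyloxy-3-(3-benzyloxy-4,5-dimethoxyphenyl)-6-methoxychromene-4,5,8-trione | COC1=C(OCc2ccccc2)C(=O)c2occ(-c3cc(OC)c(OC)c(OCc4ccccc4)c3)c(=O)c2C1=O | intermediate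
16 | 5,7,8-trihydroxy-3-(3-hydroxy-4,5-dimethoxyphenyl)-6-methoxychromen-4-one | COc1cc(-c2coc3c(O)c(O)c(OC)c(O)c3c2=O)cc(O)c1OC | target

Total step count: 10. Longest linear sequence: 9 (steps 1–3 and 5–10).

Steps most likely to fail

**1. Step 9.**
- The acylquinone may be consumed before the acetal is hydrolysed. Possible causes are carbon attack of the electron-rich ring B on C8a, addition of the liberated methanol, and acid loss of the vinylogous benzyl ester at C7.
- Any acetal cleavage that runs ahead of the oxidation would let O5 close the ring.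
- The fallback forms the same O1–C8a bond without redox chemistry, by intramolecular O-arylation of an enolate. It uses only known reaction types, sets out from 5 and 7, and comes back at 16.
- Compound 5 is dibenzylated (BnBr, K2CO3, DMF, 60 °C) to 1-[2,4,5-tris(benzyloxy)-3-methoxyphenyl]ethanone F1.
- NBS in MeCN then brominates the one free ring position to give 1-[3,4,6-tris(benzyloxy)-2-bromo-5-methoxyphenyl]ethanone F2.
- Claisen–Schmidt condensation with 7 should give (E)-1-[3,4,6-tris(benzyloxy)-2-bromo-5-methoxyphenyl]-3-(3-benzyloxy-4,5-dimethoxyphenyl)prop-2-en-1-one F3.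
- Thallium(III) nitrate rearrangement as in step 7 should give (±)-1-[3,4,6-tris(benzyloxy)-2-bromo-5-methoxyphenyl]-2-(3-benzyloxy-4,5-dimethoxyphenyl)-3,3-dimethoxypropan-1-one F4.
- Aqueous acid in THF should give (±)-3-[3,4,6-tris(benzyloxy)-2-bromo-5-methoxyphenyl]-2-(3-benzyloxy-4,5-dimethoxyphenyl)-3-oxopropanal F5. Every ring-A oxygen in it is benzylated, so no phenol can compete.
- Ullmann-type closure (CuI cat., 1,10-phenanthroline, K2CO3, DMF, 90 °C) displaces the bromide to give 5,7,8-tris(benzyloxy)-3-(3-benzyloxy-4,5-dimethoxyphenyl)-6-methoxychromen-4-one F6.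
- Hydrogenolysis under the conditions of step 10 leads to 16.

**2. Step 3.**
- Persulfate hydroxylation typically stops at low conversion, over-oxidation to tar competes, and the hot acid hydrolysis may cost part of the benzyl ether.
- The fallback replaces direct C–H oxidation with halogenation, borylation and oxidation. It sets out from 3 and comes back at 5.
- NBS in MeCN at 0 °C brominates para to the free phenol to give 1-(4-benzyloxy-5-bromo-2-hydroxy-3-methoxyphenyl)ethanone F7.
- Miyaura borylation (B2pin2, PdCl2(dppf), KOAc, dioxane, 90 °C) gives 1-[4-benzyloxy-2-hydroxy-3-methoxy-5-(4,4,5,5-tetramethyl-1,3,2-dioxaborolan-2-yl)phenyl]ethanone F8.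
- Sodium perborate in THF/H2O at rt then converts the C–B bond into the C5 hydroxyl of 5.

**3. Step 8.**
- Under base the acidic α-proton may trigger E1cB loss of methoxide, after which the freed O5 phenoxide would close the ring.
- The phenoxide stage is also prone to air oxidation.
- The fallback changes the protecting-group strategy to a fluoride-labile one that is removed in a buffered, nearly neutral medium. It sets out from 8 and comes back at 11.
- TIPSOTf and 2,6-lutidine in CH2Cl2 give (E)-1-[4-benzyloxy-3-methoxy-2,5-bis(triisopropylsilyloxy)phenyl]-3-(3-benzyloxy-4,5-dimethoxyphenyl)prop-2-en-1-one F9.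
- The thallium(III) nitrate rearrangement of step 7 should give (±)-1-[4-benzyloxy-3-methoxy-2,5-bis(triisopropylsilyloxy)phenyl]-2-(3-benzyloxy-4,5-dimethoxyphenyl)-3,3-dimethoxypropan-1-one F10.
- TBAF buffered with AcOH in THF at 0 °C under Ar then releases 11.

Further compounds

F1 | step 9 | 1-[2,4,5-tris(benzyloxy)-3-methoxyphenyl]ethanone | CC(=O)c1cc(OCc2ccccc2)c(OCc2ccccc2)c(OC)c1OCc1ccccc1
F2 | step 9 | 1-[3,4,6-tris(benzyloxy)-2-bromo-5-methoxyphenyl]ethanone | CC(=O)c1c(Br)c(OCc2ccccc2)c(OCc2ccccc2)c(OC)c1OCc1ccccc1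
F3 | step 9 | (E)-1-[3,4,6-tris(benzyloxy)-2-bromo-5-methoxyphenyl]-3-(3-benzyloxy-4,5-dimethoxyphenyl)prop-2-en-1-one | COc1cc(/C=C/C(=O)c2c(Br)c(OCc3ccccc3)c(OCc3ccccc3)c(OC)c2OCc2ccccc2)cc(OCc2ccccc2)c1OC
F4 | step 9 | (±)-1-[3,4,6-tris(benzyloxy)-2-bromo-5-methoxyphenyl]-2-(3-benzyloxy-4,5-dimethoxyphenyl)-3,3-dimethoxypropan-1-one | COC(OC)C(C(=O)c1c(Br)c(OCc2ccccc2)c(OCc2ccccc2)c(OC)c1OCc1ccccc1)c1cc(OC)c(OC)c(OCc2ccccc2)c1
F5 | step 9 | (±)-3-[3,4,6-tris(benzyloxy)-2-bromo-5-methoxyphenyl]-2-(3-benzyloxy-4,5-dimethoxyphenyl)-3-oxopropanal | O=CC(C(=O)c1c(Br)c(OCc2ccccc2)c(OCc2ccccc2)c(OC)c1OCc1ccccc1)c1cc(OC)c(OC)c(OCc2ccccc2)c1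
F6 | step 9 | 5,7,8-tris(benzyloxy)-3-(3-benzyloxy-4,5-dimethoxyphenyl)-6-methoxychromen-4-one | COc1c(OCc2ccccc2)c2c(=O)c(-c3cc(OC)c(OC)c(OCc4ccccc4)c3)coc2c(OCc2ccccc2)c1OCc1ccccc1
F7 | step 3 | 1-(4-benzyloxy-5-bromo-2-hydroxy-3-methoxyphenyl)ethanone | CC(=O)c1cc(Br)c(OCc2ccccc2)c(OC)c1O
F8 | step 3 | 1-[4-benzyloxy-2-hydroxy-3-methoxy-5-(4,4,5,5-tetramethyl-1,3,2-dioxaborolan-2-yl)phenyl]ethanone | CC(=O)c1cc(B2OC(C)(C)C(C)(C)O2)c(OCc2ccccc2)c(OC)c1O
F9 | step 8 | (E)-1-[4-benzyloxy-3-methoxy-2,5-bis(triisopropylsilyloxy)phenyl]-3-(3-benzyloxy-4,5-dimethoxyphenyl)prop-2-en-1-one | COc1cc(/C=C/C(=O)c2cc(O[Si](C(C)C)(C(C)C)C(C)C)c(OCc3ccccc3)c(OC)c2O[Si](C(C)C)(C(C)C)C(C)C)cc(OCc2ccccc2)c1OC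
F10 | step 8 | (±)-1-[4-benzyloxy-3-methoxy-2,5-bis(triisopropylsilyloxy)phenyl]-2-(3-benzyloxy-4,5-dimethoxyphenyl)-3,3-dimethoxypropan-1-one | COC(OC)C(C(=O)c1cc(O[Si](C(C)C)(C(C)C)C(C)C)c(OCc2ccccc2)c(OC)c1O[Si](C(C)C)(C(C)C)C(C)C)c1cc(OC)c(OC)c(OCc2ccccc2)c1
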